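The constants were drawn at random within sensible limits; the run is a simulation.

What stands in this flask at the end of its run, and has anything stopped it?

starting material 0.90 M; free catalyst 45 mM; time 8.0 d

    starting material + free catalyst ⇌ catalyst intermediate A (K1 = 0.88 /M, k1 = 0.0031 /M/s)
    catalyst intermediate A → catalyst intermediate B (k2 = 0.0067 /s)
    catalyst intermediate B ⇌ free catalyst + target (K3 = 1.1 M, k3 = 4.1 × 10⁻⁴ /s)
    target ⇌ isomer of the product (K4 = 0.61, k4 = 7.6 × 10⁻⁶ /s)

- the reaction counts as stopped when no species that holds the starting material changes by six tenths of a point or more over the second half of the time
- run time (flask): 8.0 d

* at 8.0 d, what has stopped the reaction, if anything has (no working catalyst is left / it is still moving / forward and back rates have come level / all of the starting material has reacted)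
* part of the starting material gone at 8.0 d
* the target standing at 8.0 d, as a percentage of the starting material charged
* the isomer of the product standing at 8.0 d, as a percentage of the starting material charged

Starting material binds free catalyst as catalyst intermediate A, which goes on irreversibly to catalyst intermediate B. B releases target and free catalyst, and target isomerises reversibly. The binding half-life, forward rate only and charges held, is 0.058 d, short against the run. That is one step's forward rate, not the whole uptake, but the step after it is irreversible, so I expect full conversion.

Two numbers seem not to go together in this flask. Write k = 7.6 × 10⁻⁶ /s for the forward isomerisation and K = 0.61 for its equilibrium constant. The forward half-life of target by isomerisation, the way back not counted, is 1.1 d, short against the run, and that forward rate, counted over the run, gives a factor of 0.523%. Yet the balance gives 62.1% as f, the equilibrium target share, target over target plus isomer.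

I integrate the isomerisation at a steady sum S of target and isomer. The rate of target is −k[target] + (k/K)[isomer], so target's distance from fS falls exponentially at λ = k + k/K = 1.73 /d. The relaxation half-life is 0.400 d, shorter than the forward one, and the run holds 20.0 of them. Target therefore decays towards fS, not towards zero: this is thermodynamic control.

The balance of the release step puts a share h = 33.7% of the catalyst in B, with target at f times the charge. That gives target 61.1% and isomer 37.2%.

The forecast says all of the starting material has reacted, with conversion 100%, target 61.1% and isomer 37.3%: “The target and isomer relax within about 14 h to their 0.61 ratio”.

The simulation gives all of the starting material has reacted, with conversion 100%, target 61.1% and isomer 37.3%, so the forecast holds.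

The standing split in this flask is 62.1%, level with f. The way back is the reason: in the run of this flask without the falling back of isomer to target, target drops from 61.1% to 0.835%. In the neighbour flask with 0.027 M of free catalyst, f and h put 1.01% of the starting material charged in catalyst intermediate B and give target 61.5%. The computed neighbour flask stands at 61.5% target, with catalyst intermediate B at 1.00% of the starting material charged.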